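**Retrosynthetic overview**
1. Target acid ⇐ ethyl enoate ⇐ methyl ketone (Horner–Wadsworth–Emmons). The C9–C11 bond comes from cross-coupling of the tetrasubstituted C8=C9 enol triflate of a trans-decalone.
2. The C4 quaternary centre comes from HAT-initiated radical addition of the ring A alkene (C3=C4) to acrolein, anti to the angular methyl, followed by Wittig isopropylidenation.
3. Rings A and B close together in one intramolecular Diels–Alder reaction of an acyclic 1,7,9-decatrien-3-one. Ring A is the cycloaddition ring, ring B the tether ring, and the step sets C5 and C10.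
4. Trienone ⇐ isopropenyl Grignard reagent + α-methyl ester ⇐ invertive coupling of methyl (R)-lactate triflate with a dienyl Grignard reagent. The lactate-derived C8 centre steers the cycloaddition and is erased at the enol triflate stage.

Assumption: labdane-type labels are used (ring A = C1–C5 + C10, ring B = C5–C10; C4 carries Me and the 4-methylpent-3-enyl chain, C10 the angular Me, C8 the vinylic Me, C9 the side chain C11–C15). The SMILES is read as 4S,5S,10S, that is a trans-decalin with 5-H α, 10-Me β, 4-Me β (axial) and the 4-chain α (equatorial).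

**Step 1**
Reactants: 1 5-bromo-2-methylpent-2-ene
Product: 2 (2E)-5-bromo-2-methylpent-2-enal
Conditions: SeO2 (1.1 equiv), 1,4-dioxane, 80 °C
Reagents that add atoms: selenium dioxide O=[Se]=O
Why: Riley allylic oxidation (ene reaction, then [2,3]-shift of the allylseleninic acid) attacks only the methyl trans to the chain, so the enal is E, and the primary bromide is inert.

**Step 2**
Reactants: 2 (2E)-5-bromo-2-methylpent-2-enal
Product: 3 (3E)-6-bromo-3-methylhexa-1,3-diene
Conditions: Ph3PCH3Br, n-BuLi, THF, −78 → 0 °C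
Reagents that add atoms: methyltriphenylphosphonium bromide C[P+](c1ccccc1)(c1ccccc1)c1ccccc1.[Br-]
Why: Wittig methylenation of the enal keeps the E trisubstituted alkene and gives the terminal 1,3-diene, the ylide adding to the aldehyde far faster than it attacks the primary bromide at low temperature.

**Step 3**
Reactants: 4 methyl (R)-lactate
Product: 5 methyl (2R)-2-{[(trifluoromethyl)sulfonyl]oxy}propanoate
Conditions: Tf2O, 2,6-lutidine, CH2Cl2, −78 → 0 °C
Reagents that add atoms: trifluoromethanesulfonic anhydride O=S(=O)(OS(=O)(=O)C(F)(F)F)C(F)(F)F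
Why: O-sulfonylation does not touch the C–O stereocentre, so the bought R configuration is retained in an excellent SN2 electrophile.

**Step 4**
Reactants: 3 (3E)-6-bromo-3-methylhexa-1,3-diene; 5 methyl (2R)-2-{[(trifluoromethyl)sulfonyl]oxy}propanoate
Product: 7 methyl (2R,5E)-2,6-dimethylocta-5,7-dienoate, via dienylmagnesium bromide 6 (not isolated)
Conditions: 3, Mg, THF, 35 °C; then added to 5, ZnCl2 (5 mol %), THF, 0 °C
Reagents that add atoms: none
Why: Zinc-catalysed sp3–sp3 cross-coupling of an α-triflyloxy ester with a Grignard reagent (through a triorganozincate) is a clean SN2 displacement with inversion; it turns the lactate centre into C8, and the descriptor stays R only because the priorities change.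

**Step 5**
Reactants: 7 methyl (2R,5E)-2,6-dimethylocta-5,7-dienoate
Product: 9 (4R,7E)-2,4,8-trimethyldeca-1,7,9-trien-3-one, via Weinreb amide 8 (not isolated)
Conditions: MeNH(OMe)·HCl (1.5 equiv), isopropenylmagnesium bromide (6 equiv), THF, −20 → 0 °C; poured into cold 1 M HCl
Reagents that add atoms: isopropenylmagnesium bromide C=C(C)[Mg]Br
Why: One-pot Weinreb ketone synthesis, in which the Grignard reagent first makes the magnesium amide that converts the ester into 8 and then adds once; the chelated tetrahedral adduct blocks over-addition and shields the α-stereocentre until the quench.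

**Step 6**
Reactants: 9 (4R,7E)-2,4,8-trimethyldeca-1,7,9-trien-3-one
Product: 10 (2R,4aS,8aS)-2,5,8a-trimethyl-3,4,4a,7,8,8a-hexahydronaphthalen-1(2H)-one (trans-fused, C3=C4 alkene, C9 ketone)
Conditions: toluene (0.02 M), BHT (cat.), 110 °C, sealed tube, 24–36 h
Reagents that add atoms: none
Why: Type 1 intramolecular Diels–Alder reaction, in which the matched (E)-diene/isopropenyl ketone pair closes ring A (cycloaddition ring) and ring B (tether ring) through the chair-like, carbonyl-exo/methyl-endo transition state that gives the trans fusion; the diene methyl penalises the cis-fused alternative, and the C8 methyl sits equatorial (an axial one would meet the nascent angular methyl), which fixes C5 as S and C10 as S.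

**Step 7**
Reactants: 10 (2R,4aS,8aS)-2,5,8a-trimethyl-3,4,4a,7,8,8a-hexahydronaphthalen-1(2H)-one
Product: 11 3-[(1S,4aS,6R,8aS)-1,4a,6-trimethyl-5-oxodecahydronaphthalen-1-yl]propanal
Conditions: Fe(acac)3 (0.3 equiv), PhSiH3 (2.5 equiv), acrolein (3 equiv), EtOH/ethylene glycol 5:1, 60 °C
Reagents that add atoms: acrolein C=CC=O
Why: HAT-initiated reductive olefin coupling (iron hydride, Giese addition), in which H adds to C3 and the tertiary C4 radical attacks acrolein from the α face, opposite the axial C10 methyl, so the new chain is equatorial, the C4 methyl axial and C4 is S.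

**Step 8**
Reactants: 11 3-[(1S,4aS,6R,8aS)-1,4a,6-trimethyl-5-oxodecahydronaphthalen-1-yl]propanal
Product: 12 (2R,4aS,5S,8aS)-2,5,8a-trimethyl-5-(4-methylpent-3-en-1-yl)octahydronaphthalen-1(2H)-one
Conditions: i-PrPPh3I, n-BuLi, THF, 0 °C; then 11, −78 → 0 °C
Reagents that add atoms: isopropyltriphenylphosphonium iodide CC(C)[P+](c1ccccc1)(c1ccccc1)c1ccccc1.[I-]
Why: Wittig olefination is selective for the aldehyde, because the C9 ketone lies between a quaternary and a tertiary carbon and does not react, and any epimerisation at C8 is harmless.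

**Step 9**
Reactants: 12 (2R,4aS,5S,8aS)-2,5,8a-trimethyl-5-(4-methylpent-3-en-1-yl)octahydronaphthalen-1(2H)-one
Product: 14 (4aS,5S,8aS)-2,5,8a-trimethyl-5-(4-methylpent-3-en-1-yl)-3,4,4a,5,6,7,8,8a-octahydronaphthalen-1-yl trifluoromethanesulfonate, via potassium enolate 13 (not isolated)
Conditions: KN(SiMe3)2, THF, −78 → 0 °C; PhNTf2, 0 °C → rt; cold 0.5 M HCl wash
Reagents that add atoms: N-phenylbis(trifluoromethanesulfonimide) O=S(=O)(N(c1ccccc1)S(=O)(=O)C(F)(F)F)C(F)(F)F
Why: Enol triflate formation is regiospecific because C8 carries the only α-hydrogen (C10 is quaternary); it places the tetrasubstituted C8=C9 alkene and removes the now redundant C8 stereocentre.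

**Step 10**
Reactants: 14 (4aS,5S,8aS)-2,5,8a-trimethyl-5-(4-methylpent-3-en-1-yl)-3,4,4a,5,6,7,8,8a-octahydronaphthalen-1-yl trifluoromethanesulfonate; 15 2-(2-bromoethyl)-2-methyl-1,3-dioxolane
Product: 18 4-[(4aS,5S,8aS)-2,5,8a-trimethyl-5-(4-methylpent-3-en-1-yl)-3,4,4a,5,6,7,8,8a-octahydronaphthalen-1-yl]butan-2-one, via ketal Grignard reagent 16 (not isolated), via coupled ketal 17 (not isolated)
Conditions: 15, Mg, THF, 25 °C; then 14, Fe(acac)3 (10 mol %), THF/NMP, −20 → 0 °C; then 2 M HCl, rt, 3 h
Reagents that add atoms: water O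
Why: Iron-catalysed Kumada-type coupling of an alkenyl triflate with a primary alkyl Grignard reagent forms C9–C11 with retention of the alkene position and without β-hydride loss, and the acidic work-up hydrolyses the dioxolane to the methyl ketone.

**Step 11**
Reactants: 18 4-[(4aS,5S,8aS)-2,5,8a-trimethyl-5-(4-methylpent-3-en-1-yl)-3,4,4a,5,6,7,8,8a-octahydronaphthalen-1-yl]butan-2-one
Product: 19 ethyl (2E)-3-methyl-5-[(4aS,5S,8aS)-2,5,8a-trimethyl-5-(4-methylpent-3-en-1-yl)-3,4,4a,5,6,7,8,8a-octahydronaphthalen-1-yl]pent-2-enoate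
Conditions: (EtO)2P(O)CH2CO2Et, NaH, THF, 0 → 50 °C; minor Z isomer removed on silica
Reagents that add atoms: triethyl phosphonoacetate CCOC(=O)CP(=O)(OCC)OCC
Why: Horner–Wadsworth–Emmons olefination of an unhindered methyl ketone gives mainly the E enoate (about 5:1), with the larger alkyl chain trans to the ester.

**Step 12**
Reactants: 19 ethyl (2E)-3-methyl-5-[(4aS,5S,8aS)-2,5,8a-trimethyl-5-(4-methylpent-3-en-1-yl)-3,4,4a,5,6,7,8,8a-octahydronaphthalen-1-yl]pent-2-enoate
Product: 21 (2E)-3-methyl-5-[(4aS,5S,8aS)-2,5,8a-trimethyl-5-(4-methylpent-3-en-1-yl)-3,4,4a,5,6,7,8,8a-octahydronaphthalen-1-yl]pent-2-enoic acid, via lithium carboxylate 20 (not isolated)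
Conditions: LiOH, THF/MeOH/H2O, 50 °C; then 1 M HCl
Reagents that add atoms: lithium hydroxide [Li+].[OH-]
Why: Saponification followed by acidification frees the acid without touching the three alkenes or the three stereocentres.

**Compound list**
1 | 5-bromo-2-methylpent-2-ene | CC(C)=CCCBr | starting material
2 | (2E)-5-bromo-2-methylpent-2-enal | O=C/C(C)=C/CCBr | intermediate
3 | (3E)-6-bromo-3-methylhexa-1,3-diene | C=C/C(C)=C/CCBr | intermediate
4 | methyl (R)-lactate | C[C@@H](O)C(=O)OC | starting material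
5 | methyl (2R)-2-{[(trifluoromethyl)sulfonyl]oxy}propanoate | C[C@@H](OS(=O)(=O)C(F)(F)F)C(=O)OC | intermediate
6 | [(3E)-4-methylhexa-3,5-dien-1-yl]magnesium bromide | C=C/C(C)=C/CC[Mg]Br | intermediate
7 | methyl (2R,5E)-2,6-dimethylocta-5,7-dienoate | C=C/C(C)=C/CC[C@@H](C)C(=O)OC | intermediate
8 | (2R,5E)-N-methoxy-N,2,6-trimethylocta-5,7-dienamide | C=C/C(C)=C/CC[C@@H](C)C(=O)N(C)OC | intermediate
9 | (4R,7E)-2,4,8-trimethyldeca-1,7,9-trien-3-one | C=C/C(C)=C/CC[C@@H](C)C(=O)C(C)=C | intermediate
10 | (2R,4aS,8aS)-2,5,8a-trimethyl-3,4,4a,7,8,8a-hexahydronaphthalen-1(2H)-one | CC1=CCC[C@]2(C)C(=O)[C@H](C)CC[C@@H]12 | intermediate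
11 | 3-[(1S,4aS,6R,8aS)-1,4a,6-trimethyl-5-oxodecahydronaphthalen-1-yl]propanal | O=CCC[C@]1(C)CCC[C@]2(C)C(=O)[C@H](C)CC[C@@H]12 | intermediate
12 | (2R,4aS,5S,8aS)-2,5,8a-trimethyl-5-(4-methylpent-3-en-1-yl)octahydronaphthalen-1(2H)-one | CC(C)=CCC[C@]1(C)CCC[C@]2(C)C(=O)[C@H](C)CC[C@@H]12 | intermediate
13 | potassium enolate of 12 (C8=C9 enolate) | CC(C)=CCC[C@]1(C)CCC[C@]2(C)C([O-])=C(C)CC[C@@H]12.[K+] | intermediate
14 | (4aS,5S,8aS)-2,5,8a-trimethyl-5-(4-methylpent-3-en-1-yl)-3,4,4a,5,6,7,8,8a-octahydronaphthalen-1-yl trifluoromethanesulfonate | CC(C)=CCC[C@]1(C)CCC[C@]2(C)C(OS(=O)(=O)C(F)(F)F)=C(C)CC[C@@H]12 | intermediate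
15 | 2-(2-bromoethyl)-2-methyl-1,3-dioxolane | CC1(CCBr)OCCO1 | starting material
16 | [2-(2-methyl-1,3-dioxolan-2-yl)ethyl]magnesium bromide | CC1(CC[Mg]Br)OCCO1 | intermediate
17 | 2-methyl-2-{2-[(4aS,5S,8aS)-2,5,8a-trimethyl-5-(4-methylpent-3-en-1-yl)-3,4,4a,5,6,7,8,8a-octahydronaphthalen-1-yl]ethyl}-1,3-dioxolane | CC(C)=CCC[C@]1(C)CCC[C@]2(C)C(CCC3(C)OCCO3)=C(C)CC[C@@H]12 | intermediate
18 | 4-[(4aS,5S,8aS)-2,5,8a-trimethyl-5-(4-methylpent-3-en-1-yl)-3,4,4a,5,6,7,8,8a-octahydronaphthalen-1-yl]butan-2-one | CC(C)=CCC[C@]1(C)CCC[C@]2(C)C(CCC(C)=O)=C(C)CC[C@@H]12 | intermediate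
19 | ethyl (2E)-3-methyl-5-[(4aS,5S,8aS)-2,5,8a-trimethyl-5-(4-methylpent-3-en-1-yl)-3,4,4a,5,6,7,8,8a-octahydronaphthalen-1-yl]pent-2-enoate | CC(C)=CCC[C@]1(C)CCC[C@]2(C)C(CC/C(C)=C/C(=O)OCC)=C(C)CC[C@@H]12 | intermediate
20 | lithium salt of 21 | CC(C)=CCC[C@]1(C)CCC[C@]2(C)C(CC/C(C)=C/C(=O)[O-])=C(C)CC[C@@H]12.[Li+] | intermediate
21 | (2E)-3-methyl-5-[(4aS,5S,8aS)-2,5,8a-trimethyl-5-(4-methylpent-3-en-1-yl)-3,4,4a,5,6,7,8,8a-octahydronaphthalen-1-yl]pent-2-enoic acid | CC(C)=CCC[C@]1(C)CCC[C@]2(C)C(CC/C(C)=C/C(=O)O)=C(C)CC[C@@H]12 | target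

**Totals**
Total step count: 12. Longest linear sequence: 11 (steps 1, 2 and 4–12, starting from 1).

**Steps most likely to fail**

Step 6 (cycloaddition). The risks are too much cis-fused adduct and loss of the isopropenyl ketone by oligomerisation on long heating. The cis-fused adduct has the opposite C10 configuration relative to C8 and must be removed on silica.

Step 7 (radical quaternisation at C4). The risks are that acrolein polymerises, that the product aldehyde suffers under the silane conditions, and that the C4 radical is simply reduced. The fallback sets out from 10 and comes back at 11. It brings the chain in at the ester level, so that no aldehyde is exposed to the reducing medium, and corrects the oxidation level afterwards. Fe(acac)3/PhSiH3 with methyl acrylate gives the keto ester F1. LiAlH4 in THF reduces both carbonyl groups to the diol F2 (the epimers at the ring carbinol do not matter). Dess–Martin periodinane (2.5 equiv) oxidises both alcohols to give 11.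

Step 10 (sp2–sp3 coupling at a triflate next to a quaternary carbon). The risks are slow coupling and reduction of the triflate. The fallback sets out from 14 and comes back at 18. It makes the C9–C11 bond by an sp2–sp2 Heck vinylation instead. Methyl vinyl ketone, Pd(OAc)2, PPh3 and Et3N in DMF at 70 °C give the cross-conjugation-free dienone F3, a β-ionone-type system. [(Ph3P)CuH]6 in benzene with a little water reduces only the disubstituted enone alkene in the 1,4 sense and gives 18.

**Further compounds**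
F1 | step 7 | methyl 3-[(1S,4aS,6R,8aS)-1,4a,6-trimethyl-5-oxodecahydronaphthalen-1-yl]propanoate | COC(=O)CC[C@]1(C)CCC[C@]2(C)C(=O)[C@H](C)CC[C@@H]12
F2 | step 7 | 3-[(1S,4aS,6R,8aS)-5-hydroxy-1,4a,6-trimethyldecahydronaphthalen-1-yl]propan-1-ol (epimers at the ring carbinol) | OCCC[C@]1(C)CCC[C@]2(C)C(O)[C@H](C)CC[C@@H]12
F3 | step 10 | (3E)-4-[(4aS,5S,8aS)-2,5,8a-trimethyl-5-(4-methylpent-3-en-1-yl)-3,4,4a,5,6,7,8,8a-octahydronaphthalen-1-yl]but-3-en-2-one | CC(C)=CCC[C@]1(C)CCC[C@]2(C)C(/C=C/C(C)=O)=C(C)CC[C@@H]12
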